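The route rests on the O1–C2 bond of ring A (oxane O1, C2, C3, C4, C5–Br, C6). C2 is a fully substituted ether carbon at the end of the diene C7=C8–C9=C10 that carries ring B, so the bond can form and re-open through a pentadienyl cation. In one operation Re2O7 ionises an acyclic C8 bis-allylic alcohol, the C6 tertiary hydroxyl of an enantiopure C5 bromohydrin captures the cation at C2, ring A closes, C2 equilibrates and the (7E,9E)-diene emerges. The precursor comes from CrCl2/NiCl2 coupling of a geranyl-derived bromohydrin enal with a ring B alkenyl iodide whose syn-bromohydrin oxygen is silylated.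

Key step: step 12

Remarks on the chemistry (assumptions):
* Locants: ring A = oxane O1, C2 (CH3, dienyl), C3, C4, C5 (Br), C6 (two CH3); diene C7=C8–C9=C10 (CH3 on C10); ring B = cyclohexane attached to C10.
* In ring B the bromine, the hydroxyl and the side chain are all cis (syn-bromohydrin, Br equatorial, OH axial). Anti addition to an alkene cannot give this, so the secondary carbinol of a trans-diol is inverted with bromide.
* The (5R)-bromide needs the (6S)-epoxide of geranyl acetate. The common D-fructose-derived Shi ketone is expected to give the (6R)-epoxide, so its enantiomer (accessible from L-sorbose) is used.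
* The epoxide is opened to the bromohydrin before the fragment coupling, so that the acid-sensitive bis-allylic alcohol 16 is made last and used at once.
* (1S,2S,4R)-Limonene-1,2-diol and geranyl acetate are taken as commercial. Any minor (6R) antipode carried through the geranyl half becomes a diastereomer after coupling and should be removed by chromatography.

Step 1
Reactants: 1 (1S,2S,4R)-1-methyl-4-(prop-1-en-2-yl)cyclohexane-1,2-diol
Product: 2 (3aS,5R,7aS)-7a-methyl-5-(prop-1-en-2-yl)hexahydro-1,3,2-benzodioxathiole 2-oxide (trans-fused cyclic sulfite, both sulfur epimers)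
Conditions: SOCl2, Et3N, CH2Cl2, 0 °C
Reagents that add atoms: thionyl chloride, O=S(Cl)Cl
Why: Cyclic sulfite formation from a 1,2-diol with SOCl2 and an amine base; the diaxial trans-diol flips to the diequatorial chair to close the five-membered ring and no carbon stereocentre is touched.

Step 2
Reactants: 2 cyclic sulfite
Product: 3 1-[(3aS,5R,7aS)-7a-methyl-2,2-dioxohexahydro-1,3,2-benzodioxathiol-5-yl]ethan-1-one (trans-fused cyclic sulfate, methyl ketone)
Conditions: RuCl3·xH2O (cat.), NaIO4, MeCN/CCl4/H2O, 0 °C to rt
Reagents that add atoms: sodium periodate, [Na+].[O-]I(=O)(=O)=O (oxygen delivered through RuO4)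
Why: RuO4 generated from RuCl3 and NaIO4 oxidises the cyclic sulfite to the cyclic sulfate and, in the same pot, cleaves the 1,1-disubstituted alkene to the methyl ketone (oxidative alkene cleavage), with no stereocentre involved.

Step 3
Reactants: 3 keto cyclic sulfate
Product: 5 1-[(1R,3R,4S)-3-bromo-4-hydroxy-4-methylcyclohexyl]ethan-1-one, via lithium bromo sulfate 4 (not isolated)
Conditions: LiBr, THF, 0 to 40 °C; then 20% aq. H2SO4, Et2O, rt
Reagents that add atoms: lithium bromide, [Li+].[Br-]
Why: Opening of a 1,2-cyclic sulfate (epoxide-like SN2): bromide attacks the secondary carbon anti to its C–O bond and inverts it (new CHBr centre R, bromine cis to the tertiary oxygen and to the acetyl group), and acid then hydrolyses the tertiary sulfate monoester at the S–O bond with retention, so the trans-diol becomes the syn-bromohydrin.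

Step 4
Reactants: 5 syn-bromohydrin ketone
Product: 6 1-[(1R,3R,4S)-3-bromo-4-methyl-4-(triethylsilyloxy)cyclohexyl]ethan-1-one
Conditions: TESOTf, 2,6-lutidine, CH2Cl2, −78 to 0 °C
Reagents that add atoms: triethylsilyl triflate, CC[Si](CC)(CC)OS(=O)(=O)C(F)(F)F
Why: Silyl triflate silylation of a hindered tertiary alcohol with a non-nucleophilic base; the triethylsilyl ether masks the ring B oxygen for the basic steps and for the key step.

Step 5
Reactants: 6 silylated bromo ketone
Product: 8 {[(1S,2R,4R)-2-bromo-4-ethynyl-1-methylcyclohexyl]oxy}(triethyl)silane, via enol phosphate 7 (not isolated)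
Conditions: LiN(iPr)2, THF, −78 °C; ClP(O)(OEt)2; LiN(iPr)2 (2.3 equiv), −78 °C to rt; aq. NH4Cl
Reagents that add atoms: none
Why: Negishi conversion of a methyl ketone into a terminal alkyne (kinetic methyl deprotonation, O-phosphorylation, elimination of the enol phosphate); the equatorial, neopentyl-type C–Br bond has no anti-periplanar hydrogen and resists substitution, and the silyl ether prevents alkoxide-driven ring contraction of the syn-bromohydrin.

Step 6
Reactants: 8 ring B alkyne
Product: 10 {[(1S,2R,4R)-2-bromo-4-[(E)-1-iodoprop-1-en-2-yl]-1-methylcyclohexyl]oxy}(triethyl)silane, via alkenylalane 9 (not isolated)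
Conditions: AlMe3, Cp2ZrCl2 (cat.), CH2Cl2, 0 °C to rt; then I2, THF, −30 to 0 °C
Reagents that add atoms: trimethylaluminium, C[Al](C)C; iodine, II
Why: Zirconium-catalysed carboalumination (Negishi) adds CH3 and Al syn across the terminal alkyne with the methyl on the internal carbon, and iodinolysis of the C–Al bond with retention gives the (E)-alkenyl iodide.

Step 7
Reactants: 11 geranyl acetate
Product: 12 (2E)-5-[(2S)-3,3-dimethyloxiran-2-yl]-3-methylpent-2-en-1-yl acetate [(6S)-6,7-epoxygeranyl acetate]
Conditions: ent-Shi ketone (enantiomer of the D-fructose-derived ketone, 0.3 equiv), KHSO5 (as Oxone), K2CO3, Bu4NHSO4, MeCN/CH2(OMe)2/aq. Na2B4O7 buffer, 0 °C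
Reagents that add atoms: potassium peroxymonosulfate, [K+].OOS(=O)(=O)[O-]
Why: Shi epoxidation: the chiral dioxirane epoxidises the electron-rich 6,7-alkene (the 2,3-alkene is deactivated by the allylic acetate) through a spiro transition state, and the enantiomer of the D-fructose-derived ketone delivers oxygen to the face that gives the (6S)-epoxide.

Step 8
Reactants: 12 (6S)-6,7-epoxygeranyl acetate
Product: 13 (2E)-5-[(2S)-3,3-dimethyloxiran-2-yl]-3-methylpent-2-en-1-ol [(6S)-6,7-epoxygeraniol]
Conditions: K2CO3, MeOH, 0 °C to rt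
Reagents that add atoms: none
Why: Base-catalysed methanolysis (transesterification) of the acetate; the trisubstituted epoxide is inert to K2CO3/MeOH.

Step 9
Reactants: 13 (6S)-6,7-epoxygeraniol
Product: 14 (2E,6R)-6-bromo-3,7-dimethyloct-2-ene-1,7-diol
Conditions: Li2NiBr4, THF, 0 °C to rt
Reagents that add atoms: Li2NiBr4 (dilithium tetrabromonickelate), [Li+].[Li+].Br[Ni-2](Br)(Br)Br
Why: Li2NiBr4 delivers soft bromide in an SN2 opening at the less substituted epoxide carbon with inversion, turning the (6S)-epoxide into the (6R)-bromide and leaving the tertiary alcohol.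

Step 10
Reactants: 14 bromo diol
Product: 15 (2E,6R)-6-bromo-7-hydroxy-3,7-dimethyloct-2-enal
Conditions: MnO2, CH2Cl2, rt
Reagents that add atoms: none
Why: MnO2 oxidises only the allylic primary alcohol to the enal; the tertiary alcohol and the bromide are untouched and no base is present that could re-close the epoxide.

Step 11
Reactants: 10 ring B alkenyl iodide; 15 bromohydrin enal
Product: 16 (3R,6E,9E)-3-bromo-10-[(1R,3R,4S)-3-bromo-4-methyl-4-(triethylsilyloxy)cyclohexyl]-2,6-dimethylundeca-6,9-diene-2,8-diol (C8 bis-allylic alcohol in target locants, both C8 epimers)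
Conditions: CrCl2, NiCl2 (cat.), DMSO, rt
Reagents that add atoms: none
Why: Nozaki–Hiyama–Kishi coupling: zerovalent nickel (formed by divalent chromium) inserts into the alkenyl iodide with retention of the E geometry, transmetalation gives an alkenyl trivalent chromium species that adds 1,2 to the enal; free hydroxyls and unactivated secondary bromides are tolerated and the new C8 centre forms as both epimers, which is of no consequence.

Step 12
Reactants: 16 C8 bis-allylic alcohol
Product: 19 {[(1S,2R,4R)-2-bromo-4-[(2E,4E)-5-[(2S,5R)-5-bromo-2,6,6-trimethyloxan-2-yl]penta-2,4-dien-2-yl]-1-methylcyclohexyl]oxy}(triethyl)silane, via perrhenate ester 17 (not isolated), via pentadienyl cation 18 (not isolated)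
Conditions: Re2O7 (5 mol %), CH2Cl2, 0 °C to rt; Et3N quench
Reagents that add atoms: none
Why: Re2O7 converts the C8 hydroxyl into a perrhenate ester that ionises (directly or after transposition) to a pentadienyl cation delocalised over C2, C8 and C10, and the C6 tertiary hydroxyl adds to the C2 terminus, closing ring A by a 6-exo-trig attack through a chair while the remaining π-system settles as the conjugated (7E,9E)-diene. The closest known reaction type is the Re2O7-catalysed transposition of allylic alcohols with capture by a pendant hydroxyl to give oxanes under thermodynamic control; a tertiary nucleophile and a fully substituted terminus are more demanding but belong to the same class. The new O1–C2 ether is still doubly allylic and re-ionises under the same conditions, so C2 is set by equilibration and relayed from C5: in the chair with C5–Br equatorial the epimers differ in whether the C2 methyl (target) or the C2 dienyl group is syn-axial to a C6 methyl, a difference expected to be small, so the target epimer should be isolated by chromatography and the other epimer returned to the same conditions. The step needs site-selective ionisation, which the bis-allylic C8 carbinol secures over the β-bromo tertiary C6 carbinol, and capture at C2 only, which is secured because the ring B oxygen is silylated (no capture at C10), capture at C8 by water merely regenerates 16, and only the C6 oxygen can form a six-membered ring. The C8 configuration and the original alkene geometry are erased in the cation and are therefore irrelevant.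

Step 13
Reactants: 19 triethylsilyl ether of the target
Product: 20 (1S,2R,4R)-2-bromo-4-[(2E,4E)-5-[(2S,5R)-5-bromo-2,6,6-trimethyloxan-2-yl]penta-2,4-dien-2-yl]-1-methylcyclohexan-1-ol (target)
Conditions: Bu4NF, AcOH (1:1), THF, 0 °C to rt
Reagents that add atoms: none
Why: Fluoride-mediated desilylation buffered with acetic acid, so that neither a free alkoxide next to the cis bromine (semipinacol ring contraction) nor strong acid (ionisation of the dienyl ether) is present.

Compound list
1 | (1S,2S,4R)-1-methyl-4-(prop-1-en-2-yl)cyclohexane-1,2-diol (limonene-1,2-diol, trans-diaxial, tertiary OH cis to isopropenyl) | CC(=C)[C@@H]1CC[C@](C)(O)[C@@H](O)C1 | starting material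
2 | (3aS,5R,7aS)-7a-methyl-5-(prop-1-en-2-yl)hexahydro-1,3,2-benzodioxathiole 2-oxide (sulfur epimers) | CC(=C)[C@@H]1CC[C@](C)(OS(=O)O2)[C@@H]2C1 | intermediate
3 | 1-[(3aS,5R,7aS)-7a-methyl-2,2-dioxohexahydro-1,3,2-benzodioxathiol-5-yl]ethan-1-one | CC(=O)[C@@H]1CC[C@](C)(OS(=O)(=O)O2)[C@@H]2C1 | intermediate
4 | lithium (1S,2R,4R)-4-acetyl-2-bromo-1-methylcyclohexyl sulfate | CC(=O)[C@@H]1CC[C@](C)(OS(=O)(=O)[O-])[C@H](Br)C1.[Li+] | intermediate
5 | 1-[(1R,3R,4S)-3-bromo-4-hydroxy-4-methylcyclohexyl]ethan-1-one | CC(=O)[C@@H]1CC[C@](C)(O)[C@H](Br)C1 | intermediate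
6 | 1-[(1R,3R,4S)-3-bromo-4-methyl-4-(triethylsilyloxy)cyclohexyl]ethan-1-one | CC(=O)[C@@H]1CC[C@](C)(O[Si](CC)(CC)CC)[C@H](Br)C1 | intermediate
7 | diethyl 1-[(1R,3R,4S)-3-bromo-4-methyl-4-(triethylsilyloxy)cyclohexyl]ethenyl phosphate | C=C(OP(=O)(OCC)OCC)[C@@H]1CC[C@](C)(O[Si](CC)(CC)CC)[C@H](Br)C1 | intermediate
8 | {[(1S,2R,4R)-2-bromo-4-ethynyl-1-methylcyclohexyl]oxy}(triethyl)silane | C#C[C@@H]1CC[C@](C)(O[Si](CC)(CC)CC)[C@H](Br)C1 | intermediate
9 | dimethyl{(E)-2-[(1R,3R,4S)-3-bromo-4-methyl-4-(triethylsilyloxy)cyclohexyl]prop-1-en-1-yl}alane | C/C(=C\[Al](C)C)[C@@H]1CC[C@](C)(O[Si](CC)(CC)CC)[C@H](Br)C1 | intermediate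
10 | {[(1S,2R,4R)-2-bromo-4-[(E)-1-iodoprop-1-en-2-yl]-1-methylcyclohexyl]oxy}(triethyl)silane | C/C(=C\I)[C@@H]1CC[C@](C)(O[Si](CC)(CC)CC)[C@H](Br)C1 | intermediate
11 | geranyl acetate, (2E)-3,7-dimethylocta-2,6-dien-1-yl acetate | CC(C)=CCC/C(C)=C/COC(C)=O | starting material
12 | (2E)-5-[(2S)-3,3-dimethyloxiran-2-yl]-3-methylpent-2-en-1-yl acetate | CC1(C)O[C@H]1CC/C(C)=C/COC(C)=O | intermediate
13 | (2E)-5-[(2S)-3,3-dimethyloxiran-2-yl]-3-methylpent-2-en-1-ol | CC1(C)O[C@H]1CC/C(C)=C/CO | intermediate
14 | (2E,6R)-6-bromo-3,7-dimethyloct-2-ene-1,7-diol | CC(C)(O)[C@H](Br)CC/C(C)=C/CO | intermediate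
15 | (2E,6R)-6-bromo-7-hydroxy-3,7-dimethyloct-2-enal | CC(C)(O)[C@H](Br)CC/C(C)=C/C=O | intermediate
16 | (3R,6E,9E)-3-bromo-10-[(1R,3R,4S)-3-bromo-4-methyl-4-(triethylsilyloxy)cyclohexyl]-2,6-dimethylundeca-6,9-diene-2,8-diol (C8 epimers) | CC(C)(O)[C@H](Br)CC/C(C)=C/C(O)/C=C(\C)[C@@H]1CC[C@](C)(O[Si](CC)(CC)CC)[C@H](Br)C1 | intermediate
17 | C8 perrhenate ester of 16 | CC(C)(O)[C@H](Br)CC/C(C)=C/C(O[Re](=O)(=O)=O)/C=C(\C)[C@@H]1CC[C@](C)(O[Si](CC)(CC)CC)[C@H](Br)C1 | intermediate
18 | pentadienyl cation (C2/C8/C10) as perrhenate ion pair | CC(C)(O)[C@H](Br)CC[C+](C)/C=C/C=C(\C)[C@@H]1CC[C@](C)(O[Si](CC)(CC)CC)[C@H](Br)C1.[O-][Re](=O)(=O)=O | intermediate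
19 | {[(1S,2R,4R)-2-bromo-4-[(2E,4E)-5-[(2S,5R)-5-bromo-2,6,6-trimethyloxan-2-yl]penta-2,4-dien-2-yl]-1-methylcyclohexyl]oxy}(triethyl)silane | C/C(=C\C=C\[C@]1(C)CC[C@@H](Br)C(C)(C)O1)[C@@H]1CC[C@](C)(O[Si](CC)(CC)CC)[C@H](Br)C1 | intermediate
20 | (1S,2R,4R)-2-bromo-4-[(2E,4E)-5-[(2S,5R)-5-bromo-2,6,6-trimethyloxan-2-yl]penta-2,4-dien-2-yl]-1-methylcyclohexan-1-ol | C/C(=C\C=C\[C@]1(C)CC[C@@H](Br)C(C)(C)O1)[C@@H]1CC[C@](C)(O)[C@H](Br)C1 | target

Total step count: 13 (six to the alkenyl iodide 10, four to the enal 15, three from the coupling to the target).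
Longest linear sequence: 9 steps (steps 1–6, 11, 12, 13).

The three steps most likely to fail

Step 12. The equilibrium between the C2 epimers may lie near parity or on the wrong side. The cation may also be drained by proton loss to trienes, or by acid cleavage of the silyl ether followed by capture at C10. The fallback closes ring A under kinetic, stereospecific control; it sets out from 10 and 15 and comes back to the route at 19. The coupling of 10 with 15 is repeated with CrCl2 bound to a stoichiometric chiral oxazoline sulfonamide ligand (NiCl2 cat., Et3N, THF, rt), the ligand enantiomer being chosen to give the single C8 epimer (3R,6E,8S,9E)-3-bromo-10-[(1R,3R,4S)-3-bromo-4-methyl-4-(triethylsilyloxy)cyclohexyl]-2,6-dimethylundeca-6,9-diene-2,8-diol F1. Ph3PAuCl/AgOTf (monovalent gold, CH2Cl2, 4 Å molecular sieves, −20 °C) should then cyclise this diol by the known stereospecific dehydrative cyclisation of monoallylic diols. This is a formal syn-SN2' displacement (anti alkoxyauration, then anti elimination of the C8 hydroxyl), in which the (8S) carbinol and the (E)-C2=C7 alkene should be translated into the (2S) ether and the (E)-C7=C8 alkene of 19.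

Step 3. Attack of bromide at the secondary carbon passes the axial acetyl group and may be slow. Meanwhile the tertiary C–O bond may ionise, in the cyclic sulfate or during hydrolysis of the sulfate monoester, leading to elimination, to the regioisomeric bromide or to loss of the tertiary configuration. The fallback replaces the cyclic electrophile by a stepwise sulfonate displacement; it sets out from 1 and comes back to the route at 6. MsCl/pyridine (CH2Cl2, 0 °C) should sulfonylate only the secondary hydroxyl to give (1S,2S,5R)-2-hydroxy-2-methyl-5-(prop-1-en-2-yl)cyclohexyl methanesulfonate F2. TESOTf/2,6-lutidine then silylates the tertiary hydroxyl, which blocks epoxide closure, to give (1S,2S,5R)-2-methyl-5-(prop-1-en-2-yl)-2-(triethylsilyloxy)cyclohexyl methanesulfonate F3. LiBr in DMPU at 60 °C should displace the mesylate with inversion to give {[(1S,2R,4R)-2-bromo-1-methyl-4-(prop-1-en-2-yl)cyclohexyl]oxy}(triethyl)silane F4. Ozonolysis of the isopropenyl group (O3, CH2Cl2/MeOH, −78 °C; Me2S) then gives 6.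

Step 5. Under two successive charges of LiN(iPr)2 the substrate may lose HBr, or the ring methine next to the carbonyl may be deprotonated and the material diverted. The fallback olefinates the ketone instead of passing through the alkyne; it sets out from 6 and comes back to the route at 10, so that steps 5 and 6 are both bypassed. Boron-Wittig reaction with LiCH(Bpin)2 (from CH2(Bpin)2 and lithium 2,2,6,6-tetramethylpiperidide, THF, −78 °C to rt) should give, with boron trans to the ring, {[(1S,2R,4R)-2-bromo-1-methyl-4-[(E)-1-(4,4,5,5-tetramethyl-1,3,2-dioxaborolan-2-yl)prop-1-en-2-yl]cyclohexyl]oxy}(triethyl)silane F5. Iododeboronation (NaOH, then I2, THF, 0 °C), which retains the alkene geometry, then gives 10.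

Further compounds
F1 | step 12 | (3R,6E,8S,9E)-3-bromo-10-[(1R,3R,4S)-3-bromo-4-methyl-4-(triethylsilyloxy)cyclohexyl]-2,6-dimethylundeca-6,9-diene-2,8-diol | CC(C)(O)[C@H](Br)CC/C(C)=C/[C@H](O)/C=C(\C)[C@@H]1CC[C@](C)(O[Si](CC)(CC)CC)[C@H](Br)C1
F2 | step 3 | (1S,2S,5R)-2-hydroxy-2-methyl-5-(prop-1-en-2-yl)cyclohexyl methanesulfonate | CC(=C)[C@@H]1CC[C@](C)(O)[C@@H](OS(C)(=O)=O)C1
F3 | step 3 | (1S,2S,5R)-2-methyl-5-(prop-1-en-2-yl)-2-(triethylsilyloxy)cyclohexyl methanesulfonate | CC(=C)[C@@H]1CC[C@](C)(O[Si](CC)(CC)CC)[C@@H](OS(C)(=O)=O)C1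
F4 | step 3 | {[(1S,2R,4R)-2-bromo-1-methyl-4-(prop-1-en-2-yl)cyclohexyl]oxy}(triethyl)silane | CC(=C)[C@@H]1CC[C@](C)(O[Si](CC)(CC)CC)[C@H](Br)C1
F5 | step 5 | {[(1S,2R,4R)-2-bromo-1-methyl-4-[(E)-1-(4,4,5,5-tetramethyl-1,3,2-dioxaborolan-2-yl)prop-1-en-2-yl]cyclohexyl]oxy}(triethyl)silane | C/C(=C\B1OC(C)(C)C(C)(C)O1)[C@@H]1CC[C@](C)(O[Si](CC)(CC)CC)[C@H](Br)C1
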